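**Plan**

1. Retrosynthesis: after the three acetates, the C7–C8 bond is cut. This opens ring B (ten-membered carbocycle C1–C10) and ring C (γ-lactone C7–O–C19–C17–C8) together, giving a seco keto aldehyde with a C8 ketone and a C7 aldehyde.
2. Enabling feature: C7–O and C8–OH form a 1,2-diol hidden in ring C (pinacol retron). C8 is β to the lactone carbonyl C19, so the ketone sits in a samarium-chelating β-keto ester, and C7 is the carbonyl carbon of an easily reduced (5Z)-enal.
3. Further cuts: C8–C17 (Claisen condensation), C4–C5 (B-alkyl Suzuki–Miyaura), C9–C10 ([2,3]-Wittig from a C12 ether), C1–C2 and C1–C15 (enolate chemistry on carvone).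
4. Forward: ring A is (S)-carvone; the quaternary C1, C2 and C14–O are set, the enone is transposed to a C12 allylic alcohol, C10/C9 are set, the two arms are completed, then rings B and C close in one step.
5. Stereochemistry: C14 from carvone; C1 by methylation anti to the isopropenyl group; C2 by catalyst-controlled transfer hydrogenation; C10/C9 by a suprafacial [2,3] shift from a C12–O set by epoxidation anti to C14–O; 5Z from a (Z)-vinyl iodide; C7, C8 and C17 in the key step.

Key step: step 18

Remark: target (briarane) numbering is used for all intermediates (ring A = C1/C10–C14; methyls C15 on C1, C16 on C5, C18 on C17, C20 on C11; "upper face" of ring A = the face of the C1–C2 bond); C17 of the β-keto esters made in steps 16 and 17 is assumed to be configurationally labile and is drawn without configuration until step 18.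

Step 1
Reactants: 1 (S)-carvone; 2 3-(trimethylsilyl)prop-2-ynal
Product: 3 propargylic aldol adduct (isomer mixture at C1 and C2)
Conditions: LiN(iPr)2, THF, −78 °C; then 2, −78 °C; aq. NH4Cl
Reagents that add atoms: none
Why: Kinetic α′-deprotonation of carvone at C1 and lithium aldol addition to the ynal form the C1–C2 bond; the two new centers need no control because both are erased and reset in steps 2 to 4.

Step 2
Reactants: 3 propargylic aldol adduct
Product: 4 alkynoyl 1,3-diketone
Conditions: Dess–Martin periodinane, NaHCO3, CH2Cl2, 0 °C to rt (used at once)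
Reagents that add atoms: none
Why: Dess–Martin oxidation of a β-hydroxy ketone gives the 1,3-diketone, which removes the uncontrolled carbinol center and acidifies C1–H for the next step.

Step 3
Reactants: 4 alkynoyl 1,3-diketone
Product: 5 quaternary diketone
Conditions: MeI, K2CO3, acetone, rt
Reagents that add atoms: iodomethane (CI)
Why: C-Alkylation of the stabilized 1,3-diketone enolate should place iodomethane on the face of C1 anti to the adjacent C14 isopropenyl group, so C15 ends up trans to it and the quaternary C1 has the target configuration.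

Step 4
Reactants: 5 quaternary diketone
Product: 6 C2 propargylic alcohol
Conditions: RuCl[(S,S)-TsDPEN](p-cymene) (cat.), HCO2H/Et3N (5:2), CH2Cl2, rt
Reagents that add atoms: none
Why: Noyori asymmetric transfer hydrogenation of an alkynyl ketone is catalyst-controlled (the alkynyl group takes the place of the aryl group in the usual model) and should give the (S)-carbinol of 6, which is the spatial arrangement of (2R) in the target, while the hindered conjugated C10 ketone is left alone.

Step 5
Reactants: 6 C2 propargylic alcohol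
Product: 9 C2/C14 diacetate, via methoxy hydroperoxide 7 (not isolated), via acetyl peroxide 8 (not isolated)
Conditions: O3, CH2Cl2/MeOH, NaHCO3, −78 °C; N2 purge; then Ac2O, Et3N, DMAP, 0 °C to rt
Reagents that add atoms: ozone ([O-][O+]=O); methanol (CO); acetic anhydride (CC(=O)OC(C)=O)
Why: Ozonolysis of the 1,1-disubstituted alkene in methanol (enone and silyl alkyne are inert at −78 °C) followed by Criegee rearrangement of the acylated hydroperoxide moves C14 to oxygen with retention, and the C2–OH is acetylated in the same pot.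

Step 6
Reactants: 9 C2/C14 diacetate
Product: 10 C2/C14 diol
Conditions: HCl (1.25 M in MeOH, cat.), MeOH, rt
Reagents that add atoms: none
Why: Acid-catalysed transesterification removes both acetates without forming alkoxides, which should avoid retro-aldol cleavage at the quaternary C1 and vinylogous β-elimination of the C14 oxygen.

Step 7
Reactants: 10 C2/C14 diol
Product: 11 bis-TBS enone
Conditions: TBSOTf, 2,6-lutidine, CH2Cl2, −78 to 0 °C
Reagents that add atoms: tert-butyldimethylsilyl trifluoromethanesulfonate (CC(C)(C)[Si](C)(C)OS(=O)(=O)C(F)(F)F)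
Why: Silyl ether formation with the reactive triflate protects the two hindered secondary alcohols with a non-chelating group that is removed by fluoride at the end.

Step 8
Reactants: 11 bis-TBS enone
Product: 13 epoxy ketone (terminal alkyne), via silylalkynyl epoxy ketone 12 (not isolated)
Conditions: 30% H2O2, NaOH (cat.), MeOH/THF, 0 °C; then K2CO3, rt
Reagents that add atoms: hydrogen peroxide (OO)
Why: Weitz–Scheffer nucleophilic epoxidation should add hydroperoxide axially to C12 on the lower face, anti to the C14 silyloxy group and the axial C2 arm (as carvone itself does), and carbonate in methanol then cleaves the alkynyl C–Si bond.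

Step 9
Reactants: 13 epoxy ketone (terminal alkyne)
Product: 15 C12 allylic alcohol (alkyne), via epoxy hydrazone 14 (not isolated)
Conditions: N2H4·H2O, AcOH, MeOH/THF, 0 °C to rt, under N2
Reagents that add atoms: none
Why: Wharton transposition (hydrazone formation, epoxide opening, loss of N2) gives the transposed allylic alcohol with C10=C11; the C12–O bond of the epoxide is kept, so C12–OH stays on the lower face.

Step 10
Reactants: 15 C12 allylic alcohol (alkyne)
Product: 16 C12 allylic alcohol (vinyl)
Conditions: H2 (1 atm), Pd/CaCO3 poisoned with Pb(OAc)2, quinoline, EtOAc, rt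
Reagents that add atoms: none
Why: Semi-hydrogenation of the terminal alkyne over poisoned palladium gives the C3=C4 vinyl group needed for hydroboration and should not touch the trisubstituted ring alkene.

Step 11
Reactants: 16 C12 allylic alcohol (vinyl); 17 methyl bromoacetate
Product: 18 methyl (allyloxy)acetate
Conditions: NaH (1.2 equiv), Bu4NI (cat.), THF, 0 °C; then 17, 0 °C to rt
Reagents that add atoms: none
Why: Williamson etherification of the allylic alkoxide with a reactive α-bromo ester installs C9 and C8 on the C12 oxygen as the [2,3]-Wittig precursor.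

Step 12
Reactants: 18 methyl (allyloxy)acetate
Product: 19 C9 α-hydroxy ester
Conditions: LiN(iPr)2 (1.2 equiv), THF, −78 to −10 °C; aq. NH4Cl
Reagents that add atoms: none
Why: In the ester-enolate [2,3]-Wittig rearrangement the C10–C9 bond forms suprafacially on the lower face that carried the C12 oxygen (setting C10 with H10 on the upper face) and the alkene returns to C11=C12; C8 should take the exo position away from C1 and its lower-face methyl, which gives (9R).

Step 13
Reactants: 19 C9 α-hydroxy ester
Product: 20 C9 silyloxy ester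
Conditions: TBSOTf, 2,6-lutidine, CH2Cl2, −78 to 0 °C
Reagents that add atoms: tert-butyldimethylsilyl trifluoromethanesulfonate (CC(C)(C)[Si](C)(C)OS(=O)(=O)C(F)(F)F)
Why: Silylation of the secondary alcohol gives the non-chelating C9 ether needed for Felkin–Anh control in the key step.

Step 14
Reactants: 21 but-2-yn-1-ol
Product: 23 (Z)-3-iodobut-2-en-1-ol, via cyclic vinylalanate 22 (not isolated)
Conditions: NaAlH2(OCH2CH2OMe)2, Et2O, 0 °C to rt; then I2, THF, −78 °C to rt
Reagents that add atoms: iodine (II)
Why: Alkoxide-directed trans-hydroalumination of the propargylic alcohol and iodine cleavage of the C–Al bond with retention give the (Z)-vinyl iodide, which fixes the later C5=C6 geometry.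

Step 15
Reactants: 20 C9 silyloxy ester; 23 (Z)-3-iodobut-2-en-1-ol
Product: 25 (5Z)-allylic alcohol ester, via B-alkyl-9-BBN 24 (not isolated)
Conditions: 9-BBN, THF, 0 °C to rt; then 23, PdCl2(dppf) (cat.), AsPh3, Cs2CO3, DMF/H2O, rt
Reagents that add atoms: none
Why: Anti-Markovnikov hydroboration of the monosubstituted alkene and B-alkyl Suzuki–Miyaura coupling with retention at the vinyl iodide form C4–C5 and give the (5Z)-trisubstituted alkene; the ester, silyl ethers and free alcohol are tolerated.

Step 16
Reactants: 25 (5Z)-allylic alcohol ester; 26 methyl propanoate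
Product: 27 β-keto ester (C17 epimers)
Conditions: 26 (4.2 equiv), LiN(iPr)2 (4 equiv), THF, −78 °C; then 25; −78 to −40 °C; aq. NH4Cl
Reagents that add atoms: none
Why: In this crossed Claisen condensation the preformed propanoate enolate (no free amide base, so C9–H is not removed) acylates on the activated α-silyloxy ester and the product is protected as its enolate; C17 forms as a labile mixture.

Step 17
Reactants: 27 β-keto ester (C17 epimers)
Product: 28 seco keto aldehyde
Conditions: MnO2, CH2Cl2, 0 °C to rt
Reagents that add atoms: none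
Why: Allylic oxidation with MnO2 is selective for the C7 alcohol under neutral conditions, which should keep the Z-enal geometry and leave the β-keto ester untouched.

Step 18
Reactants: 28 seco keto aldehyde
Product: 30 tris-TBS lactone (rings A to C complete), via pinacol diol ester 29 (not isolated)
Conditions: SmI2 (3 equiv), THF, −78 °C, slow addition of 28 (final 1 mM), no HMPA; then rt
Reagents that add atoms: none
Why: SmI2 should reduce the conjugated C7 aldehyde first to a samarium ketyl that couples with the C8 ketone, which is activated and held by chelation of trivalent samarium between O8 and the C19 ester carbonyl; a second electron gives the bis-alkoxide, and the C7 alkoxide then attacks C19 and expels methoxide. The closest known reactions are the SmI2-promoted intramolecular pinacol coupling of β-keto esters with aldehydes and low-valent-metal pinacol macrocyclizations. Ring B closes by the C7–C8 bond in a 10-exo-trig mode at both carbonyl carbons, and ring C closes by the O–C19 bond in a 5-exo-trig acyl substitution. C8 is set by attack anti to the non-chelating C9 silyloxy group (Felkin–Anh), C7 by the samarium-bridged arrangement of O7 and O8 that puts H7 rather than C6 next to C17 (cis-diol on ring B), and C17 by reaction through the chelate on the face opposite its methyl, the two C17 epimers of 28 interconverting through the enol. The step needs reduction of the enal in preference to the α-silyloxy ketone (aldehydes are reduced much faster at −78 °C without HMPA), ring closure in preference to dimerization (slow addition, high dilution) and retention of the 5Z geometry (short-lived ketyl at low temperature).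

Step 19
Reactants: 30 tris-TBS lactone
Product: 31 tetraol lactone
Conditions: HF·pyridine, pyridine, THF, 0 °C to rt
Reagents that add atoms: none
Why: Buffered fluoride desilylation removes the three TBS ethers and should spare the lactone, the allylic C7–O bond and the tertiary alcohol.

Step 20
Reactants: 31 tetraol lactone
Product: 32 target
Conditions: Ac2O, pyridine, DMAP (cat.), CH2Cl2, rt
Reagents that add atoms: acetic anhydride (CC(=O)OC(C)=O)
Why: DMAP-catalysed acetylation esterifies the three secondary alcohols at C2, C9 and C14, while the hindered tertiary C8–OH is expected to stay free.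

**Compound list**

1 | (S)-(+)-carvone, (5S)-2-methyl-5-(prop-1-en-2-yl)cyclohex-2-en-1-one | CC(=C)[C@H]1CC=C(C)C(=O)C1 | starting material
2 | 3-(trimethylsilyl)prop-2-ynal | C[Si](C)(C)C#CC=O | starting material
3 | aldol adduct: carvone with a CH(OH)–C≡C–SiMe3 group (C2–C4) at C1; isomer mixture at C1 and C2 | CC(=C)[C@H]1CC=C(C)C(=O)C1C(O)C#C[Si](C)(C)C | intermediate
4 | 1,3-diketone: as 3 with a C2 ketone (keto/enol mixture, C1 labile) | CC(=C)[C@H]1CC=C(C)C(=O)C1C(=O)C#C[Si](C)(C)C | intermediate
5 | quaternary diketone: C15 methyl on the lower face (trans to the C14 isopropenyl), C2 ynone on the upper face | CC(=C)[C@H]1CC=C(C)C(=O)[C@@]1(C)C(=O)C#C[Si](C)(C)C | intermediate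
6 | C2 propargylic alcohol, (S) at C2 by CIP (spatially C2 of the target) | CC(=C)[C@H]1CC=C(C)C(=O)[C@@]1(C)[C@H](O)C#C[Si](C)(C)C | intermediate
7 | methoxy hydroperoxide at the former isopropenyl carbon (not isolated) | COC(C)(OO)[C@H]1CC=C(C)C(=O)[C@@]1(C)[C@H](O)C#C[Si](C)(C)C | intermediate
8 | acetyl peroxide of 7 with C2–OAc (not isolated) | COC(C)(OOC(C)=O)[C@H]1CC=C(C)C(=O)[C@@]1(C)[C@H](OC(C)=O)C#C[Si](C)(C)C | intermediate
9 | C2/C14 diacetate enone (C14–OAc on the upper face, cis to the C2 arm) | CC(=O)O[C@H]1CC=C(C)C(=O)[C@@]1(C)[C@H](OC(C)=O)C#C[Si](C)(C)C | intermediate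
10 | C2/C14 diol enone (silyl alkyne kept) | O[C@H]1CC=C(C)C(=O)[C@@]1(C)[C@H](O)C#C[Si](C)(C)C | intermediate
11 | C2/C14 bis-TBS enone | CC(C)(C)[Si](C)(C)O[C@H]1CC=C(C)C(=O)[C@@]1(C)[C@H](O[Si](C)(C)C(C)(C)C)C#C[Si](C)(C)C | intermediate
12 | silylalkynyl epoxy ketone, C11/C12 epoxide on the lower face (not isolated) | CC(C)(C)[Si](C)(C)O[C@H]1C[C@@H]2O[C@]2(C)C(=O)[C@@]1(C)[C@H](O[Si](C)(C)C(C)(C)C)C#C[Si](C)(C)C | intermediate
13 | epoxy ketone with terminal alkyne | CC(C)(C)[Si](C)(C)O[C@H]1C[C@@H]2O[C@]2(C)C(=O)[C@@]1(C)[C@H](O[Si](C)(C)C(C)(C)C)C#C | intermediate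
14 | hydrazone of 13 (not isolated) | CC(C)(C)[Si](C)(C)O[C@H]1C[C@@H]2O[C@]2(C)C(=NN)[C@@]1(C)[C@H](O[Si](C)(C)C(C)(C)C)C#C | intermediate
15 | allylic alcohol: C12–OH on the lower face, C10=C11, terminal alkyne C3≡C4 | CC(C)(C)[Si](C)(C)O[C@H]1C[C@H](O)C(C)=C[C@@]1(C)[C@H](O[Si](C)(C)C(C)(C)C)C#C | intermediate
16 | allylic alcohol as 15 with a C3=C4 vinyl group | CC(C)(C)[Si](C)(C)O[C@H]1C[C@H](O)C(C)=C[C@@]1(C)[C@H](O[Si](C)(C)C(C)(C)C)C=C | intermediate
17 | methyl bromoacetate | COC(=O)CBr | starting material
18 | methyl (allyloxy)acetate: C12–O–CH2–CO2Me | CC(C)(C)[Si](C)(C)O[C@H]1C[C@H](OCC(=O)OC)C(C)=C[C@@]1(C)[C@H](O[Si](C)(C)C(C)(C)C)C=C | intermediate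
19 | α-hydroxy ester: C9 on the lower face of C10 (H10 upper), C11=C12, (9R)-OH, C8 methyl ester | CC(C)(C)[Si](C)(C)O[C@H]1CC=C(C)[C@H]([C@@H](O)C(=O)OC)[C@@]1(C)[C@H](O[Si](C)(C)C(C)(C)C)C=C | intermediate
20 | C9 TBS ether of 19 | CC(C)(C)[Si](C)(C)O[C@H]1CC=C(C)[C@H]([C@@H](O[Si](C)(C)C(C)(C)C)C(=O)OC)[C@@]1(C)[C@H](O[Si](C)(C)C(C)(C)C)C=C | intermediate
21 | but-2-yn-1-ol | CC#CCO | starting material
22 | sodium cyclic vinylalanate (five-membered O–Al–C ring) (not isolated) | [Na+].CC1=CCO[Al-]1(OCCOC)OCCOC | intermediate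
23 | (Z)-3-iodobut-2-en-1-ol | C/C(I)=C/CO | intermediate
24 | B-alkyl-9-BBN at C4 (not isolated) | CC(C)(C)[Si](C)(C)O[C@H]1CC=C(C)[C@H]([C@@H](O[Si](C)(C)C(C)(C)C)C(=O)OC)[C@@]1(C)[C@H](O[Si](C)(C)C(C)(C)C)CCB1C2CCCC1CCC2 | intermediate
25 | (5Z)-allylic alcohol: complete C2–C7 arm with C7–OH, C8 methyl ester | CC(C)(C)[Si](C)(C)O[C@H]1CC=C(C)[C@H]([C@@H](O[Si](C)(C)C(C)(C)C)C(=O)OC)[C@@]1(C)[C@H](O[Si](C)(C)C(C)(C)C)CC/C(C)=C\CO | intermediate
26 | methyl propanoate | CCC(=O)OC | starting material
27 | β-keto ester: C8 ketone, C17 methyl, C19 methyl ester (C17 epimers), C7–OH | CC(C)(C)[Si](C)(C)O[C@H]1CC=C(C)[C@H]([C@@H](O[Si](C)(C)C(C)(C)C)C(=O)C(C)C(=O)OC)[C@@]1(C)[C@H](O[Si](C)(C)C(C)(C)C)CC/C(C)=C\CO | intermediate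
28 | seco keto aldehyde: as 27 with the (5Z)-enal at C7 | CC(C)(C)[Si](C)(C)O[C@H]1CC=C(C)[C@H]([C@@H](O[Si](C)(C)C(C)(C)C)C(=O)C(C)C(=O)OC)[C@@]1(C)[C@H](O[Si](C)(C)C(C)(C)C)CC/C(C)=C\C=O | intermediate
29 | pinacol diol ester: ring B closed, (7S)-OH, (8S)-OH, (17R) methyl ester side chain (not isolated) | CC(C)(C)[Si](C)(C)O[C@H]1CC=C(C)[C@@H]2[C@@H](O[Si](C)(C)C(C)(C)C)[C@@]([C@@H](C)C(=O)OC)(O)[C@@H](O)/C=C(/C)CC[C@@H](O[Si](C)(C)C(C)(C)C)[C@@]12C | intermediate
30 | tris-TBS lactone: rings A, B and C; 2,9,14-tris-OTBS, 8-OH | CC(C)(C)[Si](C)(C)O[C@H]1CC=C(C)[C@@H]2[C@@H](O[Si](C)(C)C(C)(C)C)[C@@]3(O)[C@H](/C=C(/C)CC[C@@H](O[Si](C)(C)C(C)(C)C)[C@@]12C)OC(=O)[C@@H]3C | intermediate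
31 | tetraol lactone: 2,8,9,14-tetrahydroxy | O[C@H]1CC=C(C)[C@@H]2[C@@H](O)[C@@]3(O)[C@H](/C=C(/C)CC[C@@H](O)[C@@]12C)OC(=O)[C@@H]3C | intermediate
32 | target, (1S,2R,5Z,7S,8S,9R,10S,14S,17R) | CC(=O)O[C@H]1CC=C(C)[C@@H]2[C@@H](OC(C)=O)[C@@]3(O)[C@H](/C=C(/C)CC[C@@H](OC(C)=O)[C@@]12C)OC(=O)[C@@H]3C | target

**Step count and risks**

Total: 20 steps. Longest linear sequence: 19 steps (steps 1 to 13 and 15 to 20, from (S)-carvone); step 14 is a one-step branch.

Steps most likely to fail:

- **Step 18 (key step).** Electron transfer to the C8 ketone may compete with reduction of the enal and expel the C9 silyloxy group, intermolecular coupling may outrun ring closure, or the ring may close with poor facial selectivity. The fallback sets out from 28 and returns at 30. The β-keto ester is converted with NaH and PhNTf2 into the (Z)-enol triflate F1. An intramolecular Nozaki–Hiyama–Kishi reaction (CrCl2, catalytic NiCl2, DMF, high dilution) then forms the same C7–C8 bond by addition of the vinylchromium to the enal, and the C7 alkoxide closes onto the cis ester to give the butenolide F2. Nucleophilic epoxidation of the C8=C17 bond (NaOCl, pyridine) gives the 8,17-epoxy lactone F3. Reductive opening of its C17–O bond with SmI2/MeOH (known for α,β-epoxy esters), with protonation at C17 and, if needed, DBU equilibration to the epimer with the methyl anti to C9, leads to 30.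

- **Step 9.** Hydrazone formation may stall at the C10 ketone, which is flanked by the quaternary C1 and the epoxide carbon, and the silyl ethers may suffer on prolonged heating. The fallback sets out from 11 and returns at 15. The epoxidation is run without the carbonate stage so that the silylalkynyl epoxy ketone 12 is isolated. NaBH4 reduces the ketone to the epoxy alcohol F4, and 1,1′-thiocarbonyldiimidazole with DMAP gives the imidazole-1-carbothioate F5. Bu3SnH/AIBN then generates the C10 radical, which opens the epoxide (radical variant of the transposition, Barton–McCombie-type initiation) to give the silylalkynyl allylic alcohol F6. K2CO3/MeOH removes the alkynyl silyl group.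

- **Step 16.** Acylation at the hindered C8 ester may be slow, so that self-condensation of the propanoate enolate or proton transfer from C9 takes over. The fallback sets out from 25 and returns at 28. iBu2AlH at −78 °C reduces the methyl ester to the aldehyde F7. Aldol addition of the lithium enolate of methyl propanoate gives the β-hydroxy ester F8 as an isomer mixture. Dess–Martin periodinane then oxidizes the C8 carbinol and the allylic C7 alcohol together.

Further compounds
F1 | step 18 | (Z)-enol triflate of 28 (C8–OTf cis to the C19 ester) | CC(C)(C)[Si](C)(C)O[C@H]1CC=C(C)[C@H]([C@@H](O[Si](C)(C)C(C)(C)C)/C(OS(=O)(=O)C(F)(F)F)=C(\C)C(=O)OC)[C@@]1(C)[C@H](O[Si](C)(C)C(C)(C)C)CC/C(C)=C\C=O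
F2 | step 18 | tris-TBS butenolide (rings A to C, C8=C17) | CC(C)(C)[Si](C)(C)O[C@H]1CC=C(C)[C@@H]2[C@@H](O[Si](C)(C)C(C)(C)C)C3=C(C)C(=O)O[C@H]3/C=C(/C)CC[C@@H](O[Si](C)(C)C(C)(C)C)[C@@]12C
F3 | step 18 | tris-TBS 8,17-epoxy lactone (epoxide oxygen cis to C6 on ring C) | CC(C)(C)[Si](C)(C)O[C@H]1CC=C(C)[C@@H]2[C@@H](O[Si](C)(C)C(C)(C)C)[C@@]34O[C@@]4(C)C(=O)O[C@H]3/C=C(/C)CC[C@@H](O[Si](C)(C)C(C)(C)C)[C@@]12C
F4 | step 9 | silylalkynyl epoxy alcohol (C10–OH, either epimer) | CC(C)(C)[Si](C)(C)O[C@H]1C[C@@H]2O[C@]2(C)C(O)[C@@]1(C)[C@H](O[Si](C)(C)C(C)(C)C)C#C[Si](C)(C)C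
F5 | step 9 | C10 O-imidazole-1-carbothioate of F4 | CC(C)(C)[Si](C)(C)O[C@H]1C[C@@H]2O[C@]2(C)C(OC(=S)n3ccnc3)[C@@]1(C)[C@H](O[Si](C)(C)C(C)(C)C)C#C[Si](C)(C)C
F6 | step 9 | silylalkynyl C12 allylic alcohol | CC(C)(C)[Si](C)(C)O[C@H]1C[C@H](O)C(C)=C[C@@]1(C)[C@H](O[Si](C)(C)C(C)(C)C)C#C[Si](C)(C)C
F7 | step 16 | C8 aldehyde | CC(C)(C)[Si](C)(C)O[C@H]1CC=C(C)[C@H]([C@@H](O[Si](C)(C)C(C)(C)C)C=O)[C@@]1(C)[C@H](O[Si](C)(C)C(C)(C)C)CC/C(C)=C\CO
F8 | step 16 | C8 β-hydroxy ester (isomer mixture at C8 and C17) | CC(C)(C)[Si](C)(C)O[C@H]1CC=C(C)[C@H]([C@@H](O[Si](C)(C)C(C)(C)C)C(O)C(C)C(=O)OC)[C@@]1(C)[C@H](O[Si](C)(C)C(C)(C)C)CC/C(C)=C\CO
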